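**Strategy.** Ring B (chroman numbering O1–C8a) carries three contiguous carbon substituents: C4 on C4a, the prenyl CH2 on C5 and the propyl linker on C6. The route treats C4 and the prenyl C1″ as the two allylic carbons of a cyclohexene fused at C4a–C5. That ring is made in one operation by a Diels–Alder reaction of butadiene with the o-quinone of a simple 4-(3-arylpropyl)catechol, followed by re-aromatisation; both hard C–C bonds form with fixed regiochemistry. Oxidative cleavage and double isopropylidenation then reveal two vicinal prenyl groups, of which only the one next to O1 can close the chroman. The precursor is a protected 1,3-diarylpropane available from a chalcone.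

Key step: step 5

Remark on the chemistry: the target has no stereogenic element, so no enantiocontrol is needed; the racemic or relative stereocentres of intermediates 5, 10, 13 and 21 are all destroyed later. Ring A is numbered C1 (1,1-dimethylallyl carbon), C3 (linker carbon), O4 and O6 (the oxygens on C4 and C6). ArA = 2-(methoxymethoxy)-4-{[2-(trimethylsilyl)ethoxy]methoxy}phenyl (O4-MOM, O6-SEM). ArB = 4,5-bis(methoxymethoxy)-2,3-bis(3-methylbut-2-en-1-yl)phenyl.

Step 1
Reactants: 1 2,4-dihydroxyacetophenone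
Product: 2 1-(2-hydroxy-4-{[2-(trimethylsilyl)ethoxy]methoxy}phenyl)ethan-1-one
Conditions: SEMCl (1.05 equiv), i-Pr2NEt, CH2Cl2, 0 °C → rt
Reagents that add atoms: 2-(trimethylsilyl)ethoxymethyl chloride (SEMCl), C[Si](C)(C)CCOCCl
Why: Selective Williamson-type O-alkylation: the 2-OH is held in a hydrogen bond to the acetyl group, so only the 4-OH (future O6 of ring A) is alkylated.

Step 2
Reactants: 2 1-(2-hydroxy-4-{[2-(trimethylsilyl)ethoxy]methoxy}phenyl)ethan-1-one
Product: 3 1-(ArA)ethan-1-one
Conditions: NaH, DMF, 0 °C; then MOMCl, 0 °C → rt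
Reagents that add atoms: chloromethyl methyl ether (MOMCl), COCCl
Why: After full deprotonation the chelated 2-phenoxide is alkylated by MOMCl (Williamson-type acetal ether formation), so O4 and O6 carry different base-stable groups.

Step 3
Reactants: 3 1-(ArA)ethan-1-one; 4 3,4-bis(benzyloxy)benzaldehyde
Product: 6 (E)-3-[3,4-bis(benzyloxy)phenyl]-1-(ArA)prop-2-en-1-one, via racemic 3-[3,4-bis(benzyloxy)phenyl]-3-hydroxy-1-(ArA)propan-1-one 5 (not isolated)
Conditions: KOH (50% aq.), EtOH–THF, rt
Reagents that add atoms: none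
Why: Claisen–Schmidt (crossed aldol) condensation of the methyl ketone with the non-enolisable aldehyde, E1cB dehydration of aldol 5 giving the (E)-enone; acetal and benzyl ethers are stable to hydroxide.

Step 4
Reactants: 6 (E)-3-[3,4-bis(benzyloxy)phenyl]-1-(ArA)prop-2-en-1-one
Product: 7 4-[3-(ArA)propyl]benzene-1,2-diol
Conditions: H2 (4 atm), 10% Pd/C, EtOAc–AcOH (4:1), 45 °C
Reagents that add atoms: none
Why: One-pot catalytic hydrogenation/hydrogenolysis: the C=C bond is saturated, both benzyl ethers are cleaved and the ketone is reduced through the electron-rich 2,4-dialkoxybenzylic alcohol to CH2, while the MOM and SEM acetals survive acetic acid.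

Step 5
Reactants: 7 4-[3-(ArA)propyl]benzene-1,2-diol; 8 buta-1,3-diene
Product: 11 4-[3-(ArA)propyl]-5,8-dihydronaphthalene-1,2-diol, via 4-[3-(ArA)propyl]cyclohexa-3,5-diene-1,2-dione 9 (not isolated), via racemic cis-4-[3-(ArA)propyl]-4a,5,8,8a-tetrahydronaphthalene-1,2-dione 10 (not isolated)
Conditions: Ag2O (2 equiv), Na2SO4, Et2O–CH2Cl2, −20 °C, 10 min, dark; cold filtration into 8 (ca. 30 equiv) in CH2Cl2, sealed vessel, −20 °C → rt, Ar; then Et3N (0.1 equiv), rt
Reagents that add atoms: none
Why: Ag2O dehydrogenates the catechol to the 4-alkyl-o-benzoquinone 9, whose unsubstituted enone C=C (the future C4a–C5 bond) then serves as the 2π partner for s-cis butadiene in a concerted, suprafacial normal-demand [4+2] cycloaddition; amine-catalysed double enolisation of the cis-fused dione 10 restores the arene and makes the sequence irreversible. The closest known reaction type is the Diels–Alder reaction of 4-substituted o-benzoquinones as carbodienophiles with acyclic 1,3-dienes, which leads to 5,8-dihydronaphthalene-1,2-diols. One ring is closed, the six-membered carbocycle, by intermolecular [4π+2π] cycloaddition that forms the C4a–C4 and C5–C1″ bonds together. The two ring-fusion stereocentres of 10 are set cis by the suprafacial addition and are erased on aromatisation, so nothing has to be controlled. The step needs site selectivity for the unsubstituted over the chain-bearing C=C (secured by the steric and electron-releasing effect of the alkyl group and by the fact that only this adduct can aromatise), periselectivity for C=C over hetero-Diels–Alder addition across the O=C–C=O unit (the usual preference of o-quinones that carry neither halogens nor bulky groups), and a rate advantage over quinone dimerisation and tautomerisation to the p-quinone methide (low temperature, large excess of diene, oxidant filtered off before the product catechol forms). Ring A cannot interfere, since both of its oxygens are acetal-protected and its nucleophilic carbons cannot reach the quinone through the three-carbon tether.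

Step 6
Reactants: 11 4-[3-(ArA)propyl]-5,8-dihydronaphthalene-1,2-diol
Product: 12 1,2-bis(methoxymethoxy)-4-[3-(ArA)propyl]-5,8-dihydronaphthalene
Conditions: MOMCl (3 equiv), i-Pr2NEt, CH2Cl2, 0 °C → rt
Reagents that add atoms: chloromethyl methyl ether (MOMCl), COCCl
Why: Double Williamson-type O-alkylation of the catechol under amine base masks both phenols against osmium, periodate and ylide and avoids strong base that could isomerise the dihydroarene ring.

Step 7
Reactants: 12 1,2-bis(methoxymethoxy)-4-[3-(ArA)propyl]-5,8-dihydronaphthalene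
Product: 14 2,2′-{3,4-bis(methoxymethoxy)-6-[3-(ArA)propyl]-1,2-phenylene}diacetaldehyde, via racemic cis-5,6-bis(methoxymethoxy)-8-[3-(ArA)propyl]-1,2,3,4-tetrahydronaphthalene-2,3-diol 13 (not isolated)
Conditions: OsO4 (2 mol%), NMO, acetone–H2O, rt; then NaIO4, pH 7 buffer, 0 °C; crude product used at once
Reagents that add atoms: N-methylmorpholine N-oxide (terminal source of the oxygen delivered by OsO4), C[N+]1([O-])CCOCC1; water, O
Why: Catalytic OsO4/NMO cis-dihydroxylation of the only alkene followed by periodate (Malaprade) glycol cleavage in the same pot opens the cyclohexene to the bis(arylacetaldehyde); the cis configuration of 13 follows from syn addition and is destroyed on cleavage.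

Step 8
Reactants: 14 2,2′-{3,4-bis(methoxymethoxy)-6-[3-(ArA)propyl]-1,2-phenylene}diacetaldehyde; 15 isopropyltriphenylphosphonium iodide
Product: 17 1,2-bis(methoxymethoxy)-3,4-bis(3-methylbut-2-en-1-yl)-5-[3-(ArA)propyl]benzene, via isopropylidenetriphenylphosphorane 16 (not isolated)
Conditions: 15 (3.0 equiv), n-BuLi (2.9 equiv), THF, 0 °C; then 14 in THF, −78 °C → rt
Reagents that add atoms: none
Why: Double Wittig olefination with the non-stabilised ylide 16 converts each CH2CHO arm into a 3-methylbut-2-enyl group (no alkene geometry arises), inverse addition at −78 °C limiting enolisation of the arylacetaldehydes.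

Step 9
Reactants: 17 1,2-bis(methoxymethoxy)-3,4-bis(3-methylbut-2-en-1-yl)-5-[3-(ArA)propyl]benzene
Product: 18 3-(methoxymethoxy)-4-[3-(ArB)propyl]phenol
Conditions: TBAF (5 equiv), ethylenediamine (5 equiv), DMF, 60 °C; aq. NH4Cl work-up
Reagents that add atoms: none
Why: SEM deprotection: fluoride attacks silicon and the group fragments to ethene, formaldehyde and the O6 phenoxide, while MOM ethers and prenyl groups are inert and ethylenediamine scavenges formaldehyde.

Step 10
Reactants: 18 3-(methoxymethoxy)-4-[3-(ArB)propyl]phenol; 19 1-bromo-3-methylbut-2-ene (prenyl bromide)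
Product: 20 1-[3-(ArB)propyl]-2-(methoxymethoxy)-4-[(3-methylbut-2-en-1-yl)oxy]benzene
Conditions: K2CO3, acetone, reflux
Reagents that add atoms: none
Why: Williamson etherification of the only free phenol (O6) with the SN2-reactive allylic bromide under mild carbonate base.

Step 11
Reactants: 20 1-[3-(ArB)propyl]-2-(methoxymethoxy)-4-[(3-methylbut-2-en-1-yl)oxy]benzene
Product: 22 5-(methoxymethoxy)-2-(2-methylbut-3-en-2-yl)-4-[3-(ArB)propyl]phenol, via racemic 3-(methoxymethoxy)-6-(2-methylbut-3-en-2-yl)-4-[3-(ArB)propyl]cyclohexa-2,4-dien-1-one 21 (not isolated)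
Conditions: N,N-diethylaniline, 185 °C, sealed tube, Ar
Reagents that add atoms: none
Why: Aromatic Claisen rearrangement ([3,3]-sigmatropic, chair transition state) transfers the allyl unit with inversion so that its tertiary carbon bonds to C1, the less hindered ortho carbon (C5 is flanked by O4-MOM), and dienone 21 tautomerises to the phenol with loss of its stereocentre.

Step 12
Reactants: 22 5-(methoxymethoxy)-2-(2-methylbut-3-en-2-yl)-4-[3-(ArB)propyl]phenol
Product: 23 4-{3-[4,5-dihydroxy-2,3-bis(3-methylbut-2-en-1-yl)phenyl]propyl}-6-(2-methylbut-3-en-2-yl)benzene-1,3-diol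
Conditions: TMSOTf (8 equiv), 2,2′-bipyridyl (12 equiv), MeCN, 0 °C → rt; then H2O
Reagents that add atoms: none
Why: Non-protic cleavage of the three aromatic MOM ethers by TMSOTf/2,2′-bipyridyl (silyl transfer to the aryl oxygen, then hydrolysis of the aryl silyl ethers), a buffered method chosen because it does not protonate the three alkenes.

Step 13
Reactants: 23 4-{3-[4,5-dihydroxy-2,3-bis(3-methylbut-2-en-1-yl)phenyl]propyl}-6-(2-methylbut-3-en-2-yl)benzene-1,3-diol
Product: 24 Kazinol D, 4-{3-[8-hydroxy-2,2-dimethyl-5-(3-methylbut-2-en-1-yl)-3,4-dihydro-2H-chromen-6-yl]propyl}-6-(2-methylbut-3-en-2-yl)benzene-1,3-diol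
Conditions: p-TsOH·H2O (0.2 equiv), toluene–EtOAc (5:1), 50 °C, 5 mM
Reagents that add atoms: none
Why: Acid-catalysed intramolecular Markovnikov hydroalkoxylation (6-endo cyclisation of an o-prenylphenol to a 2,2-dimethylchroman): only the C4a prenyl has an ortho hydroxyl (O1), the C5-prenyl cation can only revert in the non-nucleophilic medium, and the monosubstituted vinyl of the 1,1-dimethylallyl group is protonated far more slowly.

**Compound list**

1 | 2,4-dihydroxyacetophenone | CC(=O)c1ccc(O)cc1O | starting material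
2 | 1-(2-hydroxy-4-{[2-(trimethylsilyl)ethoxy]methoxy}phenyl)ethan-1-one | CC(=O)c1ccc(OCOCC[Si](C)(C)C)cc1O | intermediate
3 | 1-[2-(methoxymethoxy)-4-{[2-(trimethylsilyl)ethoxy]methoxy}phenyl]ethan-1-one | CC(=O)c1ccc(OCOCC[Si](C)(C)C)cc1OCOC | intermediate
4 | 3,4-bis(benzyloxy)benzaldehyde | O=Cc1ccc(OCc2ccccc2)c(OCc2ccccc2)c1 | starting material
5 | racemic aldol adduct, 3-[3,4-bis(benzyloxy)phenyl]-3-hydroxy-1-(ArA)propan-1-one | O=C(CC(O)c1ccc(OCc2ccccc2)c(OCc2ccccc2)c1)c1ccc(OCOCC[Si](C)(C)C)cc1OCOC | intermediate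
6 | (E)-3-[3,4-bis(benzyloxy)phenyl]-1-(ArA)prop-2-en-1-one | O=C(/C=C/c1ccc(OCc2ccccc2)c(OCc2ccccc2)c1)c1ccc(OCOCC[Si](C)(C)C)cc1OCOC | intermediate
7 | 4-[3-(ArA)propyl]benzene-1,2-diol | Oc1ccc(CCCc2ccc(OCOCC[Si](C)(C)C)cc2OCOC)cc1O | intermediate
8 | buta-1,3-diene | C=CC=C | starting material
9 | 4-[3-(ArA)propyl]cyclohexa-3,5-diene-1,2-dione | O=C1C=CC(CCCc2ccc(OCOCC[Si](C)(C)C)cc2OCOC)=CC1=O | intermediate
10 | racemic cis-4-[3-(ArA)propyl]-4a,5,8,8a-tetrahydronaphthalene-1,2-dione (relative configuration shown) | O=C1C(=O)C=C(CCCc3ccc(OCOCC[Si](C)(C)C)cc3OCOC)[C@H]2CC=CC[C@@H]12 | intermediate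
11 | 4-[3-(ArA)propyl]-5,8-dihydronaphthalene-1,2-diol | Oc1cc(CCCc2ccc(OCOCC[Si](C)(C)C)cc2OCOC)c2c(c1O)CC=CC2 | intermediate
12 | 1,2-bis(methoxymethoxy)-4-[3-(ArA)propyl]-5,8-dihydronaphthalene | COCOc1cc(CCCc2ccc(OCOCC[Si](C)(C)C)cc2OCOC)c2c(c1OCOC)CC=CC2 | intermediate
13 | racemic cis-5,6-bis(methoxymethoxy)-8-[3-(ArA)propyl]-1,2,3,4-tetrahydronaphthalene-2,3-diol (relative configuration shown) | COCOc1cc(CCCc2ccc(OCOCC[Si](C)(C)C)cc2OCOC)c2c(c1OCOC)C[C@H](O)[C@H](O)C2 | intermediate
14 | 2,2′-{3,4-bis(methoxymethoxy)-6-[3-(ArA)propyl]-1,2-phenylene}diacetaldehyde | COCOc1cc(CCCc2ccc(OCOCC[Si](C)(C)C)cc2OCOC)c(CC=O)c(CC=O)c1OCOC | intermediate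
15 | isopropyltriphenylphosphonium iodide | CC(C)[P+](c1ccccc1)(c1ccccc1)c1ccccc1.[I-] | starting material
16 | isopropylidenetriphenylphosphorane | CC(C)=P(c1ccccc1)(c1ccccc1)c1ccccc1 | intermediate
17 | 1,2-bis(methoxymethoxy)-3,4-bis(3-methylbut-2-en-1-yl)-5-[3-(ArA)propyl]benzene | COCOc1cc(CCCc2ccc(OCOCC[Si](C)(C)C)cc2OCOC)c(CC=C(C)C)c(CC=C(C)C)c1OCOC | intermediate
18 | 3-(methoxymethoxy)-4-[3-(ArB)propyl]phenol | COCOc1cc(CCCc2ccc(O)cc2OCOC)c(CC=C(C)C)c(CC=C(C)C)c1OCOC | intermediate
19 | 1-bromo-3-methylbut-2-ene | CC(C)=CCBr | starting material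
20 | 1-[3-(ArB)propyl]-2-(methoxymethoxy)-4-[(3-methylbut-2-en-1-yl)oxy]benzene | COCOc1cc(CCCc2ccc(OCC=C(C)C)cc2OCOC)c(CC=C(C)C)c(CC=C(C)C)c1OCOC | intermediate
21 | racemic 3-(methoxymethoxy)-6-(2-methylbut-3-en-2-yl)-4-[3-(ArB)propyl]cyclohexa-2,4-dien-1-one | COCOc1cc(CCCC2=CC(C(C)(C)C=C)C(=O)C=C2OCOC)c(CC=C(C)C)c(CC=C(C)C)c1OCOC | intermediate
22 | 5-(methoxymethoxy)-2-(2-methylbut-3-en-2-yl)-4-[3-(ArB)propyl]phenol | COCOc1cc(CCCc2cc(C(C)(C)C=C)c(O)cc2OCOC)c(CC=C(C)C)c(CC=C(C)C)c1OCOC | intermediate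
23 | 4-{3-[4,5-dihydroxy-2,3-bis(3-methylbut-2-en-1-yl)phenyl]propyl}-6-(2-methylbut-3-en-2-yl)benzene-1,3-diol | C=CC(C)(C)c1cc(CCCc2cc(O)c(O)c(CC=C(C)C)c2CC=C(C)C)c(O)cc1O | intermediate
24 | Kazinol D | C=CC(C)(C)c1cc(CCCc2cc(O)c3c(c2CC=C(C)C)CCC(C)(C)O3)c(O)cc1O | target

**Totals.** 13 steps; longest linear sequence 13 steps (1 → 24).

**Steps most likely to fail**

Step 5. The 4-alkyl-o-quinone may be lost before cycloaddition through tautomerisation to the p-quinone methide, dimerisation, addition of the diene across the dione oxygens, or redox exchange with catechol product formed early. The fallback replaces the cycloaddition by dissolving-metal reduction of a naphthalene and sets out from 3. Commercial 1,2-naphthoquinone is reduced with Na2S2O4 to naphthalene-1,2-diol F1, benzylated (BnBr, K2CO3, DMF) to 1,2-bis(benzyloxy)naphthalene F2 and formylated at C4 (POCl3, DMF) to 3,4-bis(benzyloxy)-1-naphthaldehyde F3. Claisen–Schmidt condensation of F3 with 3 should give (E)-3-[3,4-bis(benzyloxy)naphthalen-1-yl]-1-(ArA)prop-2-en-1-one F4, and hydrogenation under the conditions of step 4 should give 4-[3-(ArA)propyl]naphthalene-1,2-diol F5. Birch reduction of F5 (Li, NH3/THF, t-BuOH, −78 °C) should reduce only the unsubstituted ring, because the dilithium catecholate ring resists electron uptake, and comes back to the route at 11.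

Step 8. The basic ylide may deprotonate the arylacetaldehydes, which then undergo intramolecular aldol condensation to an indene, and the dialdehyde may form hydrates or oligomers. The fallback uses a non-basic olefination followed by deoxygenation and sets out from 14. The stabilised ylide Ph3P=C(Me)CO2Et (CH2Cl2, rt) should give diethyl (2E,2′E)-4,4′-{3,4-bis(methoxymethoxy)-6-[3-(ArA)propyl]-1,2-phenylene}bis(2-methylbut-2-enoate) F6. DIBAL-H (CH2Cl2, −78 °C) should give the bis-allylic alcohol, (2E,2′E)-4,4′-{3,4-bis(methoxymethoxy)-6-[3-(ArA)propyl]-1,2-phenylene}bis(2-methylbut-2-en-1-ol) F7. MsCl, Et3N and LiCl (DMF, 0 °C) should give the corresponding bis-allylic chloride, 1,2-bis[(2E)-4-chloro-3-methylbut-2-en-1-yl]-3,4-bis(methoxymethoxy)-6-[3-(ArA)propyl]benzene F8. LiEt3BH (THF, 0 °C) then removes both chlorides by SN2 hydride delivery and comes back to the route at 17.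

Step 11. The allyl unit may migrate to C5 between the two oxygens, the prenyl ether may ionise with loss of the allyl group, and the o-(1,1-dimethylallyl)phenol may react further at 185 °C (cyclisation to a dihydrobenzofuran, abnormal Claisen). The fallback installs the group by cross-coupling instead of a sigmatropic shift and sets out from 12. NBS (1.0 equiv, MeCN, −20 °C) should brominate ring A at C1 (para to O4-MOM) to 4-{3-[5-bromo-2-(methoxymethoxy)-4-{[2-(trimethylsilyl)ethoxy]methoxy}phenyl]propyl}-1,2-bis(methoxymethoxy)-5,8-dihydronaphthalene F9. The conditions of steps 7 and 8 are then applied to F9, passing through the racemic cis-diol, the 2,3-diol analogue of 13 bearing the ring-A bromide F10, and the dialdehyde, the ring-A bromide analogue of 14 F11, to give the bis-prenyl aryl bromide, the ring-A C1 bromide analogue of 17 F12. A γ-selective (branched) Pd-catalysed Suzuki–Miyaura coupling of F12 with prenylboronic acid pinacol ester (K3PO4, THF–H2O) should give 1,2-bis(methoxymethoxy)-3,4-bis(3-methylbut-2-en-1-yl)-5-{3-[2-(methoxymethoxy)-5-(2-methylbut-3-en-2-yl)-4-{[2-(trimethylsilyl)ethoxy]methoxy}phenyl]propyl}benzene F13. TBAF/ethylenediamine as in step 9 then comes back to the route at 22.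

**Further compounds**

F1 | step 5 | naphthalene-1,2-diol | Oc1ccc2ccccc2c1O
F2 | step 5 | 1,2-bis(benzyloxy)naphthalene | c1ccc(COc2ccc3ccccc3c2OCc2ccccc2)cc1
F3 | step 5 | 3,4-bis(benzyloxy)-1-naphthaldehyde | O=Cc1cc(OCc2ccccc2)c(OCc2ccccc2)c2ccccc12
F4 | step 5 | (E)-3-[3,4-bis(benzyloxy)naphthalen-1-yl]-1-(ArA)prop-2-en-1-one | O=C(/C=C/c1cc(OCc2ccccc2)c(OCc2ccccc2)c2ccccc12)c1ccc(OCOCC[Si](C)(C)C)cc1OCOC
F5 | step 5 | 4-[3-(ArA)propyl]naphthalene-1,2-diol | Oc1cc(CCCc2ccc(OCOCC[Si](C)(C)C)cc2OCOC)c2ccccc2c1O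
F6 | step 8 | diethyl (2E,2′E)-4,4′-{3,4-bis(methoxymethoxy)-6-[3-(ArA)propyl]-1,2-phenylene}bis(2-methylbut-2-enoate) | COCOc1cc(CCCc2ccc(OCOCC[Si](C)(C)C)cc2OCOC)c(C/C=C(\C)C(=O)OCC)c(C/C=C(\C)C(=O)OCC)c1OCOC
F7 | step 8 | (2E,2′E)-4,4′-{3,4-bis(methoxymethoxy)-6-[3-(ArA)propyl]-1,2-phenylene}bis(2-methylbut-2-en-1-ol) | COCOc1cc(CCCc2ccc(OCOCC[Si](C)(C)C)cc2OCOC)c(C/C=C(\C)CO)c(C/C=C(\C)CO)c1OCOC
F8 | step 8 | 1,2-bis[(2E)-4-chloro-3-methylbut-2-en-1-yl]-3,4-bis(methoxymethoxy)-6-[3-(ArA)propyl]benzene | COCOc1cc(CCCc2ccc(OCOCC[Si](C)(C)C)cc2OCOC)c(C/C=C(\C)CCl)c(C/C=C(\C)CCl)c1OCOC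
F9 | step 11 | 4-{3-[5-bromo-2-(methoxymethoxy)-4-{[2-(trimethylsilyl)ethoxy]methoxy}phenyl]propyl}-1,2-bis(methoxymethoxy)-5,8-dihydronaphthalene | COCOc1cc(CCCc2cc(Br)c(OCOCC[Si](C)(C)C)cc2OCOC)c2c(c1OCOC)CC=CC2
F10 | step 11 | racemic cis-2,3-diol of F9 (ring-A bromide analogue of 13) | COCOc1cc(CCCc2cc(Br)c(OCOCC[Si](C)(C)C)cc2OCOC)c2c(c1OCOC)C[C@H](O)[C@H](O)C2
F11 | step 11 | ring-A bromide analogue of dialdehyde 14 | COCOc1cc(CCCc2cc(Br)c(OCOCC[Si](C)(C)C)cc2OCOC)c(CC=O)c(CC=O)c1OCOC
F12 | step 11 | ring-A C1 bromide analogue of 17 | COCOc1cc(CCCc2cc(Br)c(OCOCC[Si](C)(C)C)cc2OCOC)c(CC=C(C)C)c(CC=C(C)C)c1OCOC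
F13 | step 11 | 1,2-bis(methoxymethoxy)-3,4-bis(3-methylbut-2-en-1-yl)-5-{3-[2-(methoxymethoxy)-5-(2-methylbut-3-en-2-yl)-4-{[2-(trimethylsilyl)ethoxy]methoxy}phenyl]propyl}benzene | COCOc1cc(CCCc2cc(C(C)(C)C=C)c(OCOCC[Si](C)(C)C)cc2OCOC)c(CC=C(C)C)c(CC=C(C)C)c1OCOC
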